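## Retrosynthetic overview

1. Target 16 ⇒ aryl ether 13: the C6 ketone and C5–H come from a C5=C6 alkene (hydroboration, oxidation). 13 ⇒ neopentyl alcohol 11 + 7-bromocoumarin 12 (C–O coupling).
2. 11 ⇒ 10 (hydrogenation of the ring C3=C4 bond) ⇒ aldehyde 9 (reduction).
3. 9 ⇒ acyclic tetraenal 8 by an amine-catalysed enantioselective intramolecular Diels–Alder reaction. Both carbocycles close in this one step (ring A from the two new σ-bonds C1–C2 and C4a–C8a, ring B from the tether), and C1, C2, C4a and C8a are set.
4. 8 ⇒ (Z)-vinyl iodide 4 + dienylboronate 7 (Suzuki). 4 ⇒ pent-4-enal 1 (Stork–Zhao olefination, then cross-metathesis with methacrolein 3). 7 ⇒ crotonaldehyde 6 + 1,1-diborylethane 5 (boron–Wittig).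
5. The (Z)-C6=C7 alkene of 8 keeps the future C5 sp2, so no stereocentre exists before the catalytic step; it is the masked α-methyl ketone.

Ring locants below are those of the naphthalene names.

Assumption: 1, 3, 5, 6 and 12 are bought; the quinine-derived amine in step 5 is taken to leave the Cα-Re/Cβ-Si face of the iminium open, and if the first run shows the opposite sense its quinidine-derived pseudo-enantiomer is used with nothing else changed.

## Route

Step 1
Reactants: 1 pent-4-enal
Product: 2 (Z)-6-iodohepta-1,5-diene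
Conditions: EtPPh3I, n-BuLi, THF, 0 °C; I2, −78 °C; NaN(SiMe3)2, −78 °C; then 1, −78 to −20 °C
Reagents that add atoms: ethyltriphenylphosphonium iodide CC[P+](c1ccccc1)(c1ccccc1)c1ccccc1.[I-]; iodine II
Why: Stork–Zhao olefination (Wittig reaction of the α-iodo ylide) gives the (Z)-vinyl iodide, iodine cis to the chain, through the kinetic cis-oxaphosphetane; the terminal alkene is inert.

Step 2
Reactants: 2 (Z)-6-iodohepta-1,5-diene; 3 methacrolein
Product: 4 (2E,6Z)-7-iodo-2-methylocta-2,6-dienal
Conditions: 3 (4 equiv), second-generation Hoveyda–Grubbs catalyst RuCl2(=CH-C6H4-2-OiPr)(H2IMes) (5 mol%), CH2Cl2, 40 °C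
Reagents that add atoms: none
Why: Olefin cross-metathesis of the terminal alkene with excess methacrolein gives the thermodynamically favoured (E)-2-methyl-enal, and the trisubstituted vinyl iodide is too hindered to engage the ruthenium carbene.

Step 3
Reactants: 5 1,1-bis(pinacolboryl)ethane; 6 (E)-but-2-enal
Product: 7 2-[(2Z,4E)-hexa-2,4-dien-2-yl]-4,4,5,5-tetramethyl-1,3,2-dioxaborolane
Conditions: LiTMP (lithium 2,2,6,6-tetramethylpiperidide), THF, 0 °C; then 6, −78 °C to rt
Reagents that add atoms: none
Why: Boron–Wittig olefination: the α-boryl carbanion adds 1,2 to the aldehyde and syn B–O elimination leaves the propenyl group trans to the remaining boronate (cis to methyl), which is the geometry needed for the diene terminus.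

Step 4
Reactants: 4 (2E,6Z)-7-iodo-2-methylocta-2,6-dienal; 7 2-[(2Z,4E)-hexa-2,4-dien-2-yl]-4,4,5,5-tetramethyl-1,3,2-dioxaborolane
Product: 8 (2E,6Z,8E,10E)-2,7,8-trimethyldodeca-2,6,8,10-tetraenal
Conditions: Pd(OAc)2 (5 mol%), SPhos (10 mol%), K3PO4, THF/H2O, 40 °C
Reagents that add atoms: none
Why: Suzuki–Miyaura alkenyl–alkenyl coupling proceeds with retention at both sp2 carbons, and the mild phosphate base spares the enal.

Step 5
Reactants: 8 (2E,6Z,8E,10E)-2,7,8-trimethyldodeca-2,6,8,10-tetraenal
Product: 10 [(1R,2R,4aS,8aR)-1,2,4a,5-tetramethyl-1,2,4a,7,8,8a-hexahydronaphthalen-1-yl]methanol, via bicyclic aldehyde 9 (not isolated)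
Conditions: 9-amino-9-deoxy-epi-quinine (20 mol%), CF3CO2H (40 mol%), CHCl3, 40 °C; then NaBH4, EtOH, 0 °C
Reagents that add atoms: none
Why: Proposed new method: the primary amine condenses with the α-branched enal to an E-iminium ion (LUMO lowered; this activation of 2-methyl-2-alkenals is known for conjugate additions), the protonated quinuclidine/trifluoroacetate pair blocks one face, and the tethered (8E,10E)-diene adds to the C2-Re/C3-Si face through the iminium-endo, anti (chair-like tether) transition state, forming C2–C11 and C3–C8 in one event and thereby C1(R), C2(R), C4a(S) and C8a(R) of 9 (trans ring fusion, 2-Me cis to CHO, 1-Me syn to 4a-Me, as fixed by the E-enal and E,E-diene geometries and the endo rule), after which hydrolysis frees the catalyst and NaBH4 reduces the aldehyde in the same pot; closest known reactions: imidazolidinone (secondary amine) iminium-catalysed intramolecular Diels–Alder reactions of α-unsubstituted trienals and primary-amine iminium-catalysed intermolecular Diels–Alder reactions of α-substituted acroleins.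

Step 6
Reactants: 10 [(1R,2R,4aS,8aR)-1,2,4a,5-tetramethyl-1,2,4a,7,8,8a-hexahydronaphthalen-1-yl]methanol
Product: 11 [(1R,2R,4aS,8aR)-1,2,4a,5-tetramethyl-1,2,3,4,4a,7,8,8a-octahydronaphthalen-1-yl]methanol
Conditions: H2 (4 atm), RhCl(PPh3)3 (5 mol%), benzene/EtOH, rt
Reagents that add atoms: none
Why: Homogeneous hydrogenation with Wilkinson's catalyst reduces the cis-disubstituted C3=C4 bond, while the trisubstituted C5=C6 bond next to quaternary C4a is left; no stereocentre is created.

Step 7
Reactants: 11 [(1R,2R,4aS,8aR)-1,2,4a,5-tetramethyl-1,2,3,4,4a,7,8,8a-octahydronaphthalen-1-yl]methanol; 12 7-bromo-2H-chromen-2-one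
Product: 13 7-{[(1R,2R,4aS,8aR)-1,2,4a,5-tetramethyl-1,2,3,4,4a,7,8,8a-octahydronaphthalen-1-yl]methoxy}-2H-chromen-2-one
Conditions: [Pd(C3H5)Cl]2 (2.5 mol%), RockPhos (6 mol%), Cs2CO3, toluene, 90 °C
Reagents that add atoms: none
Why: Buchwald-type palladium-catalysed C–O cross-coupling: the primary alkoxide binds palladium after oxidative addition of the electron-poor aryl bromide and the bulky biarylphosphine drives C–O reductive elimination, so no SN2 displacement at the neopentyl carbon is needed.

Step 8
Reactants: 13 7-{[(1R,2R,4aS,8aR)-1,2,4a,5-tetramethyl-1,2,3,4,4a,7,8,8a-octahydronaphthalen-1-yl]methoxy}-2H-chromen-2-one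
Product: 16 7-{[(1R,2R,4aS,5R,8aR)-1,2,4a,5-tetramethyl-6-oxodecahydronaphthalen-1-yl]methoxy}-2H-chromen-2-one, via C6-alkylborane 14 (not isolated), via C6-alcohol 15 (not isolated)
Conditions: BH3·SMe2, THF, 0 °C to rt; then NMO, [N(C3H7)4][RuO4] (5 mol%), 4 Å MS, CH2Cl2, rt; then DBU (cat.), rt
Reagents that add atoms: N-methylmorpholine N-oxide C[N+]1([O-])CCOCC1
Why: Brown hydroboration puts boron on the less substituted C6 and hydrogen on C5, syn from the face opposite the axial 4a-methyl, so C5 is formed as 5R (methyl equatorial, cis to 4a-Me, also the thermodynamic epimer that DBU secures), and amine-oxide C–B oxidation followed by Ley–Griffith oxidation gives the C6 ketone.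

## Compound list

1 | pent-4-enal | C=CCCC=O | starting material
2 | (Z)-6-iodohepta-1,5-diene | C=CCC/C=C(C)\I | intermediate
3 | methacrolein (2-methylprop-2-enal) | CC(=C)C=O | starting material
4 | (2E,6Z)-7-iodo-2-methylocta-2,6-dienal | O=C/C(C)=C/CC/C=C(C)\I | intermediate
5 | 1,1-bis(pinacolboryl)ethane, 2,2'-(ethane-1,1-diyl)bis(4,4,5,5-tetramethyl-1,3,2-dioxaborolane) | CC(B1OC(C)(C)C(C)(C)O1)B1OC(C)(C)C(C)(C)O1 | starting material
6 | (E)-but-2-enal (crotonaldehyde) | C/C=C/C=O | starting material
7 | 2-[(2Z,4E)-hexa-2,4-dien-2-yl]-4,4,5,5-tetramethyl-1,3,2-dioxaborolane | CC1(C)OB(OC1(C)C)/C(C)=C/C=C/C | intermediate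
8 | (2E,6Z,8E,10E)-2,7,8-trimethyldodeca-2,6,8,10-tetraenal | O=C/C(C)=C/CC/C=C(C)\C(C)=C\C=C\C | intermediate
9 | (1R,2R,4aS,8aR)-1,2,4a,5-tetramethyl-1,2,4a,7,8,8a-hexahydronaphthalene-1-carbaldehyde (trans-fused; 2-Me, CHO and H-8a on one face, 1-Me and 4a-Me on the other) | C[C@@H]1C=C[C@@]2(C)[C@@H](CCC=C2C)[C@]1(C)C=O | intermediate
10 | [(1R,2R,4aS,8aR)-1,2,4a,5-tetramethyl-1,2,4a,7,8,8a-hexahydronaphthalen-1-yl]methanol | C[C@@H]1C=C[C@@]2(C)[C@@H](CCC=C2C)[C@]1(C)CO | intermediate
11 | [(1R,2R,4aS,8aR)-1,2,4a,5-tetramethyl-1,2,3,4,4a,7,8,8a-octahydronaphthalen-1-yl]methanol | C[C@@H]1CC[C@@]2(C)[C@@H](CCC=C2C)[C@]1(C)CO | intermediate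
12 | 7-bromo-2H-chromen-2-one (7-bromocoumarin) | O=c1ccc2ccc(Br)cc2o1 | starting material
13 | 7-{[(1R,2R,4aS,8aR)-1,2,4a,5-tetramethyl-1,2,3,4,4a,7,8,8a-octahydronaphthalen-1-yl]methoxy}-2H-chromen-2-one | C[C@@H]1CC[C@@]2(C)[C@@H](CCC=C2C)[C@]1(C)COc1ccc2ccc(=O)oc2c1 | intermediate
14 | 7-{[(1R,2R,4aR,5S,6R,8aR)-6-boranyl-1,2,4a,5-tetramethyldecahydronaphthalen-1-yl]methoxy}-2H-chromen-2-one (BH2 on C6 and new H on C5 both cis to H-8a) | C[C@@H]1CC[C@@]2(C)[C@@H](CC[C@@H](B)[C@@H]2C)[C@]1(C)COc1ccc2ccc(=O)oc2c1 | intermediate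
15 | 7-{[(1R,2R,4aS,5R,6R,8aR)-6-hydroxy-1,2,4a,5-tetramethyldecahydronaphthalen-1-yl]methoxy}-2H-chromen-2-one | C[C@@H]1CC[C@@]2(C)[C@@H](CC[C@@H](O)[C@@H]2C)[C@]1(C)COc1ccc2ccc(=O)oc2c1 | intermediate
16 | 7-{[(1R,2R,4aS,5R,8aR)-1,2,4a,5-tetramethyl-6-oxodecahydronaphthalen-1-yl]methoxy}-2H-chromen-2-one | C[C@@H]1CC[C@@]2(C)[C@@H](CCC(=O)[C@@H]2C)[C@]1(C)COc1ccc2ccc(=O)oc2c1 | target

## Step count and main risks

Total step count: 8. Longest linear sequence: 7 (steps 1, 2, 4, 5, 6, 7, 8 from pent-4-enal); step 3 is the side branch.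

The three steps most likely to fail:

Step 5, the new amine-catalysed intramolecular cycloaddition. Two quaternary carbons are formed, the diene carries an inside methyl, and the α-methyl may favour the exo (cis-fused) adduct or erode the ee. The fallback replaces covalent iminium activation by chiral Lewis-acid activation. Tetraenal 8 is treated with Corey's o-tolyl oxazaborolidine activated by HNTf2 (20 mol%) in CH2Cl2 at −78 to −20 °C. This is known chemistry for enantioselective Diels–Alder reactions of 2-methyl-substituted enals and for intramolecular cases of trienals. It sets out from 8 and comes back at aldehyde 9, which is reduced with NaBH4 to 10 as before. No new compound is made (F0).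

Step 7, the C–O coupling. β-Hydride elimination at palladium would return aldehyde 9-type material, and the alkoxide may open the lactone. The fallback is a Mitsunobu etherification, which makes the bond by displacement at carbon instead of reductive elimination at palladium. Alcohol 11 is treated with 7-hydroxycoumarin (umbelliferone), PBu3 and 1,1'-(azodicarbonyl)dipiperidine in toluene at 80 °C. It sets out from 11 and comes back at 13. No new compound is made (F0).

Step 8, hydroboration in the presence of the coumarin. Borane may attack the lactone or its conjugated alkene. The fallback changes the order so that borane never meets the coumarin. Alcohol 11 is hydroborated (BH3·SMe2, THF; then NaBO3·4H2O) to the diol (1R,2R,4aS,5R,6R,8aR)-1-(hydroxymethyl)-1,2,4a,5-tetramethyldecahydronaphthalen-6-ol F1. The primary hydroxyl of F1 is then coupled selectively with 12 under the conditions of step 7, which gives 15, now isolated. The fallback sets out from 11 and comes back at 15, which is oxidised with NMO and catalytic [N(C3H7)4][RuO4] as in the second half of step 8 to give 16.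

## Further compounds

F0 | step 5 | none | none
F0 | step 7 | none | none
F1 | step 8 | (1R,2R,4aS,5R,6R,8aR)-1-(hydroxymethyl)-1,2,4a,5-tetramethyldecahydronaphthalen-6-ol | C[C@@H]1CC[C@@]2(C)[C@@H](CC[C@@H](O)[C@@H]2C)[C@]1(C)CO
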